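The plan rests on cutting C4–C5 of the ten-membered carbocycle (C1–C10): C5 is the allylic methylene of the C6=C7 alkene and C4 a plain methylene, so this bond can be made without touching C1, C3, C9 or C10. In one operation a C4 phenylsulfonyl carbanion displaces a primary allylic chloride at C5 and closes the ring. The precursor is a linear C4-sulfone/C5-chloride in which the lactone is masked as a cis-2,3-disubstituted 5-methoxyoxolane (O1, C1, C10, C11, C12) that turns both arms to one face, the alkene already has C5 and C8 cis, and O9 and O14 are 4-methoxybenzyl ethers.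

Key step: step 15

Remark 1: atom labels follow the target (C1 lactone O–CH, C3 CHMe, C6=C7 alkene, C9 acyloxy CH, C10 ring-fusion CH, C11 lactone α-carbon, C12 lactone carbonyl or acetal carbon, C13 exocyclic methylene, C14 oxygenated CH2 on C7, C15 methyl).
Remark 2: the acetal carbon C12 (compounds 13–28) and the sulfone carbon C4 of 26 are carried as epimer mixtures that converge later, so their SMILES leave these centres open.
Remark 3: short-lived metalated or onium-activated forms (enolates, alkoxides, the sulfonyl carbanion, the acyl-isourea) count as reacting forms of the numbered compounds; in-flask compounds that could be isolated are numbered.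

Step 1
Reactants: 1 (R)-4-benzyl-1,3-oxazolidin-2-one; 2 pent-4-enoyl chloride
Product: 3 (R)-4-benzyl-3-(pent-4-enoyl)-1,3-oxazolidin-2-one
Conditions: n-BuLi, THF, −78 °C; then 2, −78 → 0 °C
Reagents that add atoms: none
Why: N-acylation of the lithiated oxazolidinone by the acid chloride attaches the Evans auxiliary to the unit that becomes C1, C10, C11 and C12, and creates no stereocentre.

Step 2
Reactants: 3 N-pentenoyl oxazolidinone; 4 tert-butyl 4-oxobutanoate
Product: 5 tert-butyl (4S,5R)-5-{[(4R)-4-benzyl-2-oxo-1,3-oxazolidin-3-yl]carbonyl}-4-hydroxyoct-7-enoate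
Conditions: Bu2BOTf, i-Pr2NEt, CH2Cl2, 0 °C; 4, −78 → 0 °C; then pH 7 buffer, MeOH, H2O2
Reagents that add atoms: none
Why: Evans syn-aldol addition, in which the Z-boron enolate reacts through a chair Zimmerman–Traxler transition state on the face left open by the (R)-benzyl group and so sets C10 (R) and C9 (S) syn to each other, the tert-butyl ester being a spectator.

Step 3
Reactants: 5 aldol adduct
Product: 6 tert-butyl (4S,5R)-4-hydroxy-5-[methoxy(methyl)carbamoyl]oct-7-enoate
Conditions: MeNHOMe·HCl, AlMe3, THF, −20 → 0 °C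
Reagents that add atoms: N,O-dimethylhydroxylamine hydrochloride, CNOC.Cl
Why: Weinreb amide formation by aluminium-amide transamination, in which the aluminium alkoxide of the free C9 hydroxyl directs attack to the exocyclic imide carbonyl and the auxiliary is released without change at C9 or C10.

Step 4
Reactants: 7 (S)-3-bromo-2-methylpropan-1-ol
Product: 8 (S)-(3-bromo-2-methylpropoxy)(tert-butyl)dimethylsilane
Conditions: TBSCl, imidazole, CH2Cl2, 0 °C → rt
Reagents that add atoms: tert-butyldimethylsilyl chloride, CC(C)(C)[Si](C)(C)Cl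
Why: imidazole-mediated silylation of a primary alcohol; the stereocentre that becomes C3 is bought in and not touched.

Step 5
Reactants: 6 Weinreb amide; 8 silyl-protected bromide
Product: 10 tert-butyl (4S,5R,8R)-5-allyl-9-(tert-butyldimethylsilyloxy)-4-hydroxy-8-methyl-6-oxononanoate, via Grignard reagent 9 (not isolated)
Conditions: 8, Mg, THF, 40 °C; 6, i-PrMgCl (1.0 equiv), THF, −20 °C; then 9 (2 equiv), −20 → 0 °C; aq. NH4Cl
Reagents that add atoms: none
Why: Weinreb ketone synthesis, in which the Grignard reagent adds once to give a magnesium chelate that collapses only on work-up, the hydroxyl being masked as its magnesium alkoxide and the hindered tert-butyl ester reacting far more slowly at or below 0 °C; C3 arrives with the reagent.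

Step 6
Reactants: 10 β-hydroxy ketone
Product: 12 (5S)-5-[(4S,5S,7R)-8-(tert-butyldimethylsilyloxy)-5-hydroxy-7-methyloct-1-en-4-yl]oxolan-2-one, via anti-diol 11 (not isolated)
Conditions: Me4NBH(OAc)3, MeCN/AcOH (1:1), −30 °C; aqueous work-up; then PPTS, toluene, 80 °C
Reagents that add atoms: none
Why: Evans–Saksena hydroxyl-directed reduction (the C9 alkoxyborohydride delivers hydride intramolecularly through a chair transition state) sets C1 (S) 1,3-anti to O9, and acid-catalysed lactonisation then engages only O9, which alone can reach the ester in a five-membered ring, so O9 is masked and O1 stays free.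

Step 7
Reactants: 12 hydroxy lactone
Product: 14 (5S)-5-{(2S,3S)-2-[(2R)-3-hydroxy-2-methylpropyl]-5-methoxyoxolan-3-yl}oxolan-2-one, via lactol 13 (not isolated)
Conditions: O3, CH2Cl2/MeOH (4:1), −78 °C; Me2S, −78 °C → rt; then CSA (0.2 equiv), MeOH, rt
Reagents that add atoms: methanol, CO
Why: ozonolysis with reductive work-up unmasks the C12 aldehyde, which can close only on the free O1 to the cis-disubstituted lactol, and Fischer acetalisation in acidic methanol fixes it as the methyl acetal while methanolysis removes the primary silyl ether; C12 forms as an anomer mixture that is oxidised away in step 17.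

Step 8
Reactants: 14 lactone acetal; 15 (tert-butyldimethylsilyloxy)acetaldehyde
Product: 16 (5S)-3-[2-(tert-butyldimethylsilyloxy)-1-hydroxyethyl]-5-{(2S,3S)-2-[(2R)-3-hydroxy-2-methylpropyl]-5-methoxyoxolan-3-yl}oxolan-2-one (diastereomer mixture at the two new centres)
Conditions: LiN(i-Pr)2 (2.2 equiv), THF, −78 °C; 15, −78 °C; aq. NH4Cl
Reagents that add atoms: none
Why: aldol addition of the lactone lithium enolate (formed beside the C4 alkoxide) to the aldehyde joins C7 to C6; the two new centres form without control and are erased in step 9.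

Step 9
Reactants: 16 aldol adduct
Product: 18 (3E,5S)-3-[2-(tert-butyldimethylsilyloxy)ethylidene]-5-{(2S,3S)-5-methoxy-2-[(2R)-2-methyl-3-(methylsulfonyloxy)propyl]oxolan-3-yl}oxolan-2-one, via bis-mesylate 17 (not isolated)
Conditions: MsCl (3 equiv), Et3N, CH2Cl2, 0 °C; then DBU, 0 °C
Reagents that add atoms: methanesulfonyl chloride, CS(=O)(=O)Cl
Why: mesylation of both hydroxyls followed by E1cB elimination of the β-mesyloxy lactone should give the conjugated alkylidene lactone in its thermodynamically favoured (E) geometry, which places C5 anti to the carbonyl and therefore cis to C8, while the primary C4 mesylate is kept as the leaving group for step 11.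

Step 10
Reactants: 18 alkylidene lactone mesylate
Product: 19 (2R)-3-{(2S,3R)-3-[(1S,3E)-5-(tert-butyldimethylsilyloxy)-1-hydroxy-3-(hydroxymethyl)pent-3-en-1-yl]-5-methoxyoxolan-2-yl}-2-methylpropyl methanesulfonate
Conditions: (i-Bu)2AlH (4.5 equiv), CH2Cl2, −78 → −20 °C; aq. potassium sodium tartrate (KNaC4H4O6)
Reagents that add atoms: none
Why: aluminium hydride 1,2-reduction of the unsaturated lactone through the lactol and enal to the allylic 1,4-diol frees O9 and O14 without touching the alkene geometry, the sulfonate or the acetal at low temperature.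

Step 11
Reactants: 19 diol mesylate; 20 sodium benzenesulfinate
Product: 21 (1S,3E)-5-(tert-butyldimethylsilyloxy)-3-(hydroxymethyl)-1-{(2S,3R)-5-methoxy-2-[(2R)-2-methyl-3-(phenylsulfonyl)propyl]oxolan-3-yl}pent-3-en-1-ol
Conditions: Bu4NI (0.1 equiv), DMF, 60 °C
Reagents that add atoms: none
Why: SN2 S-alkylation of the sulfinate at the primary C4 mesylate (iodide-catalysed) installs the phenyl sulfone under neutral conditions; C3 is adjacent but not involved.

Step 12
Reactants: 21 sulfone diol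
Product: 22 tert-butyl{[(2E,5S)-5-[(4-methoxybenzyl)oxy]-3-{[(4-methoxybenzyl)oxy]methyl}-5-{(2S,3R)-5-methoxy-2-[(2R)-2-methyl-3-(phenylsulfonyl)propyl]oxolan-3-yl}pent-2-en-1-yl]oxy}dimethylsilane
Conditions: 2-(4-methoxybenzyloxy)-4-methylquinoline (4 equiv), MeOTf (4 equiv), MgO, PhCF3, 0 °C → rt
Reagents that add atoms: 2-(4-methoxybenzyloxy)-4-methylquinoline, COc1ccc(COc2cc(C)c3ccccc3n2)cc1
Why: Dudley-type etherification, in which the N-methylated 2-benzyloxyquinolinium salt transfers 4-methoxybenzyl to both hydroxyls under MgO-buffered neutral conditions, avoiding base at the sulfone and acid at the acetal.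

Step 13
Reactants: 22 fully protected sulfone
Product: 23 (2E,5S)-5-[(4-methoxybenzyl)oxy]-3-{[(4-methoxybenzyl)oxy]methyl}-5-{(2S,3R)-5-methoxy-2-[(2R)-2-methyl-3-(phenylsulfonyl)propyl]oxolan-3-yl}pent-2-en-1-ol
Conditions: Bu4NF, THF, 0 °C → rt
Reagents that add atoms: none
Why: fluoride-induced Si–O cleavage of the primary silyl ether; the benzylic ethers, the acetal and the sulfone are inert.

Step 14
Reactants: 23 allylic alcohol
Product: 25 (2S,3R)-3-[(1S,3E)-5-chloro-1-[(4-methoxybenzyl)oxy]-3-{[(4-methoxybenzyl)oxy]methyl}pent-3-en-1-yl]-5-methoxy-2-[(2R)-2-methyl-3-(phenylsulfonyl)propyl]oxolane, via allylic mesylate 24 (not isolated)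
Conditions: MsCl, 2,4,6-collidine, LiCl, DMF, 0 °C
Reagents that add atoms: lithium chloride, [Li+].[Cl-]
Why: Collington–Meyers chlorination, in which the allylic mesylate formed in situ is displaced by chloride in an SN2 reaction at the primary carbon without allylic transposition or loss of alkene geometry.

Step 15
Reactants: 25 linear allylic chloride sulfone
Product: 26 (3aR,4S,6E,10R,11aS)-2-methoxy-4-[(4-methoxybenzyl)oxy]-6-{[(4-methoxybenzyl)oxy]methyl}-10-methyl-9-(phenylsulfonyl)-2,3,3a,4,5,8,9,10,11,11a-decahydrocyclodeca[b]furan (target labels 1S,3R,9S,10R,6E; C4 and C12 epimers)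
Conditions: KN(SiMe3)2 (3 equiv), THF, 0 °C, 25 added over 8 h by syringe pump (final 0.002 M); then rt
Reagents that add atoms: none
Why: KN(SiMe3)2 removes a C4–H next to the sulfone and the α-sulfonyl carbanion displaces chloride from the primary allylic C5 in an SN2 reaction, forming C4–C5. The closest known reaction type is the intramolecular alkylation of sulfone-stabilised carbanions by allylic halides used to make medium and large carbocycles. The ten-membered ring closes in a 10-exo-tet mode. C4 becomes a stereocentre under no control, which is harmless because the sulfone is excised in step 16, and C1, C3, C9, C10 and the alkene are not touched. The step needs SN2 over SN2′ (C7 is fully substituted, so attack there would build a quaternary centre in an eight-membered ring) and ring closure over oligomerisation and base-induced loss of HCl. These are secured by slow addition at high dilution, by the cis-2,3-disubstituted oxolane that turns both arms to one face, and by the cis placement of C5 and C8 on the alkene.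

Step 16
Reactants: 26 macrocyclic sulfone
Product: 27 (3aR,4S,6E,10S,11aS)-2-methoxy-4-[(4-methoxybenzyl)oxy]-6-{[(4-methoxybenzyl)oxy]methyl}-10-methyl-2,3,3a,4,5,8,9,10,11,11a-decahydrocyclodeca[b]furan (C12 epimers)
Conditions: Na/Hg (6 % Na), Na2HPO4, MeOH/THF, −20 → 0 °C
Reagents that add atoms: none
Why: reductive desulfonylation by electron transfer from the amalgam cleaves the C4–S bond and methanol protonates C4, so both C4 epimers converge; the sulfone is homoallylic, so no alkene shift is expected, and the benzylic ethers and the acetal survive.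

Step 17
Reactants: 27 macrocyclic acetal
Product: 29 (3aR,4S,6E,10S,11aS)-4-[(4-methoxybenzyl)oxy]-6-{[(4-methoxybenzyl)oxy]methyl}-10-methyl-3a,4,5,8,9,10,11,11a-octahydrocyclodeca[b]furan-2(3H)-one, via lactol 28 (not isolated)
Conditions: AcOH/THF/H2O (3:1:1), 45 °C; work-up; then Dess–Martin periodinane, NaHCO3, CH2Cl2, rt
Reagents that add atoms: water, O
Why: acid hydrolysis of the 2-methoxyoxolane through its oxocarbenium ion gives the lactol, and Dess–Martin oxidation converts it into the γ-lactone and removes the C12 stereocentre; the 4-methoxybenzyl ethers tolerate both stages.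

Step 18
Reactants: 29 lactone
Product: 32 (3aR,4S,6E,10S,11aS)-4-[(4-methoxybenzyl)oxy]-6-{[(4-methoxybenzyl)oxy]methyl}-10-methyl-3-methylidene-3a,4,5,8,9,10,11,11a-octahydrocyclodeca[b]furan-2(3H)-one, via Mannich base 30 (not isolated), via ammonium iodide 31 (not isolated)
Conditions: LiN(i-Pr)2, THF, −78 °C; (Me2N=CH2)I, −78 → 0 °C; then MeI, MeOH, rt; then aq. NaHCO3, CH2Cl2, rt
Reagents that add atoms: N,N-dimethylmethyleneiminium iodide (Eschenmoser's salt), C=[N+](C)C.[I-]
Why: Eschenmoser methylenation (Mannich reaction of the lactone lithium enolate at C11, N-methylation, then base-induced β-elimination of trimethylamine) gives the exocyclic methylene; C11 becomes sp2 and C10, which is not acidic, keeps its configuration.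

Step 19
Reactants: 32 α-methylene lactone
Product: 33 (3aR,4S,6E,10S,11aS)-4-hydroxy-6-(hydroxymethyl)-10-methyl-3-methylidene-3a,4,5,8,9,10,11,11a-octahydrocyclodeca[b]furan-2(3H)-one
Conditions: DDQ (3 equiv), CH2Cl2/pH 7 buffer (10:1), 0 °C → rt
Reagents that add atoms: none
Why: oxidative cleavage of both 4-methoxybenzyl ethers by DDQ (benzylic hydride abstraction, then hydrolysis of the oxocarbenium ion) frees O9 and O14 without affecting the electron-poor α-methylene lactone.

Step 20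
Reactants: 33 diol
Product: 34 [(3aR,4S,6E,10S,11aS)-4-hydroxy-10-methyl-3-methylidene-2-oxo-2,3,3a,4,5,8,9,10,11,11a-decahydrocyclodeca[b]furan-6-yl]methyl acetate
Conditions: AcCl (1.1 equiv), 2,4,6-collidine, CH2Cl2, −78 °C
Reagents that add atoms: acetyl chloride, CC(=O)Cl
Why: kinetically selective acylation of the primary allylic hydroxyl over the hindered secondary C9 hydroxyl next to the ring fusion, with a weak base at −78 °C so that the lactone should not migrate to O9.

Step 21
Reactants: 34 hydroxy acetate; 35 (tert-butyldimethylsilyloxy)acetic acid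
Product: 36 (3aS,4S,6E,10S,11aS)-6-(acetoxymethyl)-10-methyl-3-methylidene-2-oxo-2,3,3a,4,5,8,9,10,11,11a-decahydrocyclodeca[b]furan-4-yl (tert-butyldimethylsilyloxy)acetate
Conditions: EDC·HCl, DMAP (0.2 equiv), CH2Cl2, 0 °C → rt
Reagents that add atoms: none
Why: Steglich esterification (carbodiimide activation and acyl transfer through the N-acylpyridinium ion) acylates the remaining C9 hydroxyl with retention at C9.

Step 22
Reactants: 36 silyl-protected glycolate
Product: 37 (3aS,4S,6E,10S,11aS)-6-(acetoxymethyl)-10-methyl-3-methylidene-2-oxo-2,3,3a,4,5,8,9,10,11,11a-decahydrocyclodeca[b]furan-4-yl hydroxyacetate (CNP0156635.1)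
Conditions: HF·pyridine, THF/pyridine, 0 °C → rt
Reagents that add atoms: none
Why: fluoride-mediated desilylation under buffered, weakly acidic conditions releases the glycolate hydroxyl and leaves the two esters and the conjugate acceptor untouched.

Compound list
1 | (R)-4-benzyl-1,3-oxazolidin-2-one | O=C1N[C@H](Cc2ccccc2)CO1 | starting material
2 | pent-4-enoyl chloride | C=CCCC(=O)Cl | starting material
3 | (R)-4-benzyl-3-(pent-4-enoyl)-1,3-oxazolidin-2-one | C=CCCC(=O)N1[C@H](Cc2ccccc2)COC1=O | intermediate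
4 | tert-butyl 4-oxobutanoate | O=CCCC(=O)OC(C)(C)C | starting material
5 | tert-butyl (4S,5R)-5-{[(4R)-4-benzyl-2-oxo-1,3-oxazolidin-3-yl]carbonyl}-4-hydroxyoct-7-enoate | CC(C)(C)OC(=O)CC[C@H](O)[C@@H](CC=C)C(=O)N1[C@H](Cc2ccccc2)COC1=O | intermediate
6 | tert-butyl (4S,5R)-4-hydroxy-5-[methoxy(methyl)carbamoyl]oct-7-enoate | CC(C)(C)OC(=O)CC[C@H](O)[C@@H](CC=C)C(=O)N(C)OC | intermediate
7 | (S)-3-bromo-2-methylpropan-1-ol | BrC[C@@H](C)CO | starting material
8 | (S)-(3-bromo-2-methylpropoxy)(tert-butyl)dimethylsilane | BrC[C@@H](C)CO[Si](C)(C)C(C)(C)C | intermediate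
9 | (S)-[3-(tert-butyldimethylsilyloxy)-2-methylpropyl]magnesium bromide | Br[Mg]C[C@@H](C)CO[Si](C)(C)C(C)(C)C | intermediate
10 | tert-butyl (4S,5R,8R)-5-allyl-9-(tert-butyldimethylsilyloxy)-4-hydroxy-8-methyl-6-oxononanoate | CC(C)(C)OC(=O)CC[C@H](O)[C@@H](CC=C)C(=O)C[C@@H](C)CO[Si](C)(C)C(C)(C)C | intermediate
11 | tert-butyl (4S,5R,6S,8R)-5-allyl-9-(tert-butyldimethylsilyloxy)-4,6-dihydroxy-8-methylnonanoate | CC(C)(C)OC(=O)CC[C@H](O)[C@@H](CC=C)[C@@H](O)C[C@@H](C)CO[Si](C)(C)C(C)(C)C | intermediate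
12 | (5S)-5-[(4S,5S,7R)-8-(tert-butyldimethylsilyloxy)-5-hydroxy-7-methyloct-1-en-4-yl]oxolan-2-one | O=C1CC[C@H](O1)[C@@H](CC=C)[C@@H](O)C[C@@H](C)CO[Si](C)(C)C(C)(C)C | intermediate
13 | (5S)-5-{(2S,3S)-2-[(2R)-3-(tert-butyldimethylsilyloxy)-2-methylpropyl]-5-hydroxyoxolan-3-yl}oxolan-2-one (anomers) | O=C1CC[C@H](O1)[C@H]2CC(O)O[C@H]2C[C@@H](C)CO[Si](C)(C)C(C)(C)C | intermediate
14 | (5S)-5-{(2S,3S)-2-[(2R)-3-hydroxy-2-methylpropyl]-5-methoxyoxolan-3-yl}oxolan-2-one (anomers) | O=C1CC[C@H](O1)[C@H]2CC(OC)O[C@H]2C[C@@H](C)CO | intermediate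
15 | (tert-butyldimethylsilyloxy)acetaldehyde | CC(C)(C)[Si](C)(C)OCC=O | starting material
16 | (5S)-3-[2-(tert-butyldimethylsilyloxy)-1-hydroxyethyl]-5-{(2S,3S)-2-[(2R)-3-hydroxy-2-methylpropyl]-5-methoxyoxolan-3-yl}oxolan-2-one (diastereomer mixture) | O=C1C(C(O)CO[Si](C)(C)C(C)(C)C)C[C@H](O1)[C@H]2CC(OC)O[C@H]2C[C@@H](C)CO | intermediate
17 | bis-methanesulfonate of 16 | O=C1C(C(OS(C)(=O)=O)CO[Si](C)(C)C(C)(C)C)C[C@H](O1)[C@H]2CC(OC)O[C@H]2C[C@@H](C)COS(C)(=O)=O | intermediate
18 | (3E,5S)-3-[2-(tert-butyldimethylsilyloxy)ethylidene]-5-{(2S,3S)-5-methoxy-2-[(2R)-2-methyl-3-(methylsulfonyloxy)propyl]oxolan-3-yl}oxolan-2-one | O=C1/C(=C/CO[Si](C)(C)C(C)(C)C)C[C@H](O1)[C@H]2CC(OC)O[C@H]2C[C@@H](C)COS(C)(=O)=O | intermediate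
19 | (2R)-3-{(2S,3R)-3-[(1S,3E)-5-(tert-butyldimethylsilyloxy)-1-hydroxy-3-(hydroxymethyl)pent-3-en-1-yl]-5-methoxyoxolan-2-yl}-2-methylpropyl methanesulfonate | CC(C)(C)[Si](C)(C)OC/C=C(/CO)C[C@H](O)[C@H]1CC(OC)O[C@H]1C[C@@H](C)COS(C)(=O)=O | intermediate
20 | sodium benzenesulfinate | [Na+].[O-]S(=O)c1ccccc1 | starting material
21 | (1S,3E)-5-(tert-butyldimethylsilyloxy)-3-(hydroxymethyl)-1-{(2S,3R)-5-methoxy-2-[(2R)-2-methyl-3-(phenylsulfonyl)propyl]oxolan-3-yl}pent-3-en-1-ol | CC(C)(C)[Si](C)(C)OC/C=C(/CO)C[C@H](O)[C@H]1CC(OC)O[C@H]1C[C@@H](C)CS(=O)(=O)c2ccccc2 | intermediate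
22 | tert-butyl{[(2E,5S)-5-[(4-methoxybenzyl)oxy]-3-{[(4-methoxybenzyl)oxy]methyl}-5-{(2S,3R)-5-methoxy-2-[(2R)-2-methyl-3-(phenylsulfonyl)propyl]oxolan-3-yl}pent-2-en-1-yl]oxy}dimethylsilane | CC(C)(C)[Si](C)(C)OC/C=C(/COCc1ccc(OC)cc1)C[C@H](OCc2ccc(OC)cc2)[C@H]3CC(OC)O[C@H]3C[C@@H](C)CS(=O)(=O)c4ccccc4 | intermediate
23 | (2E,5S)-5-[(4-methoxybenzyl)oxy]-3-{[(4-methoxybenzyl)oxy]methyl}-5-{(2S,3R)-5-methoxy-2-[(2R)-2-methyl-3-(phenylsulfonyl)propyl]oxolan-3-yl}pent-2-en-1-ol | OC/C=C(/COCc1ccc(OC)cc1)C[C@H](OCc2ccc(OC)cc2)[C@H]3CC(OC)O[C@H]3C[C@@H](C)CS(=O)(=O)c4ccccc4 | intermediate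
24 | methanesulfonate of 23 at O5 | CS(=O)(=O)OC/C=C(/COCc1ccc(OC)cc1)C[C@H](OCc2ccc(OC)cc2)[C@H]3CC(OC)O[C@H]3C[C@@H](C)CS(=O)(=O)c4ccccc4 | intermediate
25 | (2S,3R)-3-[(1S,3E)-5-chloro-1-[(4-methoxybenzyl)oxy]-3-{[(4-methoxybenzyl)oxy]methyl}pent-3-en-1-yl]-5-methoxy-2-[(2R)-2-methyl-3-(phenylsulfonyl)propyl]oxolane | ClC/C=C(/COCc1ccc(OC)cc1)C[C@H](OCc2ccc(OC)cc2)[C@H]3CC(OC)O[C@H]3C[C@@H](C)CS(=O)(=O)c4ccccc4 | intermediate
26 | (3aR,4S,6E,10R,11aS)-2-methoxy-4-[(4-methoxybenzyl)oxy]-6-{[(4-methoxybenzyl)oxy]methyl}-10-methyl-9-(phenylsulfonyl)-2,3,3a,4,5,8,9,10,11,11a-decahydrocyclodeca[b]furan | COC1O[C@H]2C[C@@H](C)C(S(=O)(=O)c3ccccc3)C/C=C(/COCc4ccc(OC)cc4)C[C@H](OCc5ccc(OC)cc5)[C@H]2C1 | intermediate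
27 | (3aR,4S,6E,10S,11aS)-2-methoxy-4-[(4-methoxybenzyl)oxy]-6-{[(4-methoxybenzyl)oxy]methyl}-10-methyl-2,3,3a,4,5,8,9,10,11,11a-decahydrocyclodeca[b]furan | COC1O[C@H]2C[C@@H](C)CC/C=C(/COCc3ccc(OC)cc3)C[C@H](OCc4ccc(OC)cc4)[C@H]2C1 | intermediate
28 | (3aR,4S,6E,10S,11aS)-4-[(4-methoxybenzyl)oxy]-6-{[(4-methoxybenzyl)oxy]methyl}-10-methyl-2,3,3a,4,5,8,9,10,11,11a-decahydrocyclodeca[b]furan-2-ol (anomers) | OC1O[C@H]2C[C@@H](C)CC/C=C(/COCc3ccc(OC)cc3)C[C@H](OCc4ccc(OC)cc4)[C@H]2C1 | intermediate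
29 | (3aR,4S,6E,10S,11aS)-4-[(4-methoxybenzyl)oxy]-6-{[(4-methoxybenzyl)oxy]methyl}-10-methyl-3a,4,5,8,9,10,11,11a-octahydrocyclodeca[b]furan-2(3H)-one | O=C1O[C@H]2C[C@@H](C)CC/C=C(/COCc3ccc(OC)cc3)C[C@H](OCc4ccc(OC)cc4)[C@H]2C1 | intermediate
30 | 3-[(dimethylamino)methyl] derivative of 29 (C11 epimers) | CN(C)CC1C(=O)O[C@H]2C[C@@H](C)CC/C=C(/COCc3ccc(OC)cc3)C[C@H](OCc4ccc(OC)cc4)[C@@H]12 | intermediate
31 | 3-[(trimethylammonio)methyl] derivative of 29, iodide | C[N+](C)(C)CC1C(=O)O[C@H]2C[C@@H](C)CC/C=C(/COCc3ccc(OC)cc3)C[C@H](OCc4ccc(OC)cc4)[C@@H]12.[I-] | intermediate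
32 | (3aR,4S,6E,10S,11aS)-4-[(4-methoxybenzyl)oxy]-6-{[(4-methoxybenzyl)oxy]methyl}-10-methyl-3-methylidene-3a,4,5,8,9,10,11,11a-octahydrocyclodeca[b]furan-2(3H)-one | C=C1C(=O)O[C@H]2C[C@@H](C)CC/C=C(/COCc3ccc(OC)cc3)C[C@H](OCc4ccc(OC)cc4)[C@@H]12 | intermediate
33 | (3aR,4S,6E,10S,11aS)-4-hydroxy-6-(hydroxymethyl)-10-methyl-3-methylidene-3a,4,5,8,9,10,11,11a-octahydrocyclodeca[b]furan-2(3H)-one | C=C1C(=O)O[C@H]2C[C@@H](C)CC/C=C(/CO)C[C@H](O)[C@@H]12 | intermediate
34 | [(3aR,4S,6E,10S,11aS)-4-hydroxy-10-methyl-3-methylidene-2-oxo-2,3,3a,4,5,8,9,10,11,11a-decahydrocyclodeca[b]furan-6-yl]methyl acetate | C=C1C(=O)O[C@H]2C[C@@H](C)CC/C=C(/COC(C)=O)C[C@H](O)[C@@H]12 | intermediate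
35 | (tert-butyldimethylsilyloxy)acetic acid | CC(C)(C)[Si](C)(C)OCC(=O)O | starting material
36 | (3aS,4S,6E,10S,11aS)-6-(acetoxymethyl)-10-methyl-3-methylidene-2-oxo-2,3,3a,4,5,8,9,10,11,11a-decahydrocyclodeca[b]furan-4-yl (tert-butyldimethylsilyloxy)acetate | C=C1C(=O)O[C@H]2C[C@@H](C)CC/C=C(/COC(C)=O)C[C@H](OC(=O)CO[Si](C)(C)C(C)(C)C)[C@@H]12 | intermediate
37 | (3aS,4S,6E,10S,11aS)-6-(acetoxymethyl)-10-methyl-3-methylidene-2-oxo-2,3,3a,4,5,8,9,10,11,11a-decahydrocyclodeca[b]furan-4-yl hydroxyacetate (CNP0156635.1) | C=C1C(=O)O[C@H]2C[C@@H](C)CC/C=C(/COC(C)=O)C[C@H](OC(=O)CO)[C@@H]12 | target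

Total step count: 22. Longest linear sequence: 21 steps (steps 1–3 and 5–22, from 1 and 2 to 37); step 4 is a one-step side branch.

Steps most likely to fail

1. Step 15. Ring closure may lose to intermolecular alkylation or to base-induced loss of HCl from the allylic chloride, because the unstabilised sulfonyl carbanion is strongly basic and the ten-membered transition state is strained. The fallback sets out from 22 and returns at 26. The sulfone of 22 is C-acylated (n-BuLi 2.1 equiv, then ClCO2Me, THF, −78 °C) to the α-methoxycarbonyl sulfone F1. Bu4NF then frees the C5 hydroxyl to give the allylic alcohol F2, and ClCO2Me with pyridine converts it into the allylic methyl carbonate F3. With Pd(PPh3)4 in THF at 65 °C under high dilution, F3 should ionise to a π-allyl complex and methoxide, and the soft sulfonyl-ester anion should attack the unsubstituted C5 terminus (Tsuji–Trost macrocyclisation) to give the macrocyclic sulfonyl ester F4. Krapcho demethoxycarbonylation (LiCl, wet DMSO, 140 °C) then gives sulfone 26.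

2. Step 9. The elimination may deliver a sizeable share of the (Z)-alkylidene lactone, and the amidine base may attack the primary mesylate. The fallback sets out from 14 and returns at 18. Compound 14 is silylated (Et3SiCl, imidazole, CH2Cl2) to the triethylsilyl ether F5. Its lactone enolate is phosphorylated and rearranged (LiN(i-Pr)2 2.2 equiv, ClP(O)(OEt)2, THF, −78 °C → rt) to the α-diethylphosphono lactone F6. Horner–Wadsworth–Emmons reaction of F6 with aldehyde 15 (LiCl, DBU, MeCN) should give the (E)-alkylidene lactone F7. PPTS in MeOH at 0 °C removes the more labile triethylsilyl group to give the primary alcohol F8, and MsCl with Et3N gives 18.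

3. Step 5. The magnesium alkoxide may lactonise onto the tert-butyl ester and the Grignard reagent may then add again, or the ester may be attacked directly. The fallback sets out from 5 and returns at 10. Lithium ethanethiolate (EtSH, n-BuLi, THF, 0 °C) cleaves the imide of 5 to the S-ethyl thioester F9 with return of 1. Bromide 8 is converted into the iodide F10 (NaI, acetone, reflux) and then into the alkylzinc iodide F11 (Zn, THF/DMA). Fukuyama coupling of F9 with F11 (PdCl2(PPh3)2, toluene/THF, rt), which tolerates esters and hydroxyls, should give ketone 10.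

Further compounds
F1 | step 15 | methyl ester at C4 of sulfone 22 (α-methoxycarbonyl sulfone, C4 epimers) | CC(C)(C)[Si](C)(C)OC/C=C(/COCc1ccc(OC)cc1)C[C@H](OCc2ccc(OC)cc2)[C@H]3CC(OC)O[C@H]3C[C@@H](C)C(C(=O)OC)S(=O)(=O)c4ccccc4
F2 | step 15 | C5 allylic alcohol of the α-methoxycarbonyl sulfone | OC/C=C(/COCc1ccc(OC)cc1)C[C@H](OCc2ccc(OC)cc2)[C@H]3CC(OC)O[C@H]3C[C@@H](C)C(C(=O)OC)S(=O)(=O)c4ccccc4
F3 | step 15 | C5 allylic methyl carbonate of the α-methoxycarbonyl sulfone | COC(=O)OC/C=C(/COCc1ccc(OC)cc1)C[C@H](OCc2ccc(OC)cc2)[C@H]3CC(OC)O[C@H]3C[C@@H](C)C(C(=O)OC)S(=O)(=O)c4ccccc4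
F4 | step 15 | macrocyclic C4 methoxycarbonyl phenyl sulfone (26 with CO2Me on C4) | COC1O[C@H]2C[C@@H](C)C(C(=O)OC)(S(=O)(=O)c3ccccc3)C/C=C(/COCc4ccc(OC)cc4)C[C@H](OCc5ccc(OC)cc5)[C@H]2C1
F5 | step 9 | triethylsilyl ether of 14 at O4 | O=C1CC[C@H](O1)[C@H]2CC(OC)O[C@H]2C[C@@H](C)CO[Si](CC)(CC)CC
F6 | step 9 | α-(diethoxyphosphoryl) lactone | O=C1C(P(=O)(OCC)OCC)C[C@H](O1)[C@H]2CC(OC)O[C@H]2C[C@@H](C)CO[Si](CC)(CC)CC
F7 | step 9 | (E)-alkylidene lactone with the O4 triethylsilyl ether | O=C1/C(=C/CO[Si](C)(C)C(C)(C)C)C[C@H](O1)[C@H]2CC(OC)O[C@H]2C[C@@H](C)CO[Si](CC)(CC)CC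
F8 | step 9 | (E)-alkylidene lactone with free C4 hydroxyl | O=C1/C(=C/CO[Si](C)(C)C(C)(C)C)C[C@H](O1)[C@H]2CC(OC)O[C@H]2C[C@@H](C)CO
F9 | step 5 | tert-butyl (4S,5R)-5-[(ethylsulfanyl)carbonyl]-4-hydroxyoct-7-enoate | CC(C)(C)OC(=O)CC[C@H](O)[C@@H](CC=C)C(=O)SCC
F10 | step 5 | (S)-tert-butyl(3-iodo-2-methylpropoxy)dimethylsilane | IC[C@@H](C)CO[Si](C)(C)C(C)(C)C
F11 | step 5 | (S)-[3-(tert-butyldimethylsilyloxy)-2-methylpropyl]zinc iodide | I[Zn]C[C@@H](C)CO[Si](C)(C)C(C)(C)C
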